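**Plan**
1. Retrosynthetic cuts, in order: the three aryl O–benzyl bonds; the oxane C3–C4 bond together with the C2–H bond, which opens the ring to an acyclic aldehyde–enol ether; the enol ether C2=C3 (back to an aryl ester C=O); the ester C–O bond; the side-chain C7–C8 bond (benzylic Grignard reagent plus terminal epoxide).
2. Forward order: C7–C8 union → ester (O1–C2) → methylenation (C3 introduced) → C4 raised to the aldehyde → the only new ring (oxane) closed at C3–C4 with hydride entering at C2 in the same flask → debenzylation.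
3. Enabling feature: O1 and the C4 oxygen are 1,3-related across C2–C3, and C2 carries both O1 and the electron-rich ring A. As the enol ether O1–C2(ring A)=C3H2, C3 is nucleophilic towards a C4 aldehyde, and the cation left at C2 is an aryl-stabilised oxocarbenium ion that a silane can reduce.
4. Stereochemistry: C6 comes from the (R)-epoxide; C4 (equatorial C–O in a chair closure) and C2 (axial hydride) are both induced by C6 in the key step.
5. Helpers: benzyl ethers on the three phenols (removed in step 9), a silyl ether on the future C4 oxygen (removed in step 6), and the trimethylsilyl group placed on O4 in the key step (removed in its work-up).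

Key step: step 8

Numbering used throughout (target): O1, C2 (bears ring A), C3, C4 (OH), C5, C6 (bears the chain C7–C8–ring B). Ring A is the 3,4-dioxygenated 5-methoxyphenyl ring; ring B is the 4-oxygenated phenyl ring. The target is (2S,4R,6S), with all three ring substituents equatorial (all-cis).

Assumption: (R)-tert-butyldimethyl[2-(oxiran-2-yl)ethoxy]silane (5) is bought as the single enantiomer; it is the epoxide left by hydrolytic kinetic resolution of the racemate.

**Step 1**
Reactants: 1 3,4-dihydroxy-5-methoxybenzaldehyde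
Product: 2 3,4-bis(benzyloxy)-5-methoxybenzaldehyde
Conditions: BnBr, K2CO3, DMF, 60 °C
Reagents that add atoms: benzyl bromide, BrCc1ccccc1
Why: Williamson ether synthesis; both catechol phenoxides are benzylated by SN2 displacement while the aldehyde is inert to K2CO3.

**Step 2**
Reactants: 2 3,4-bis(benzyloxy)-5-methoxybenzaldehyde
Product: 3 3,4-bis(benzyloxy)-5-methoxybenzoic acid
Conditions: NaClO2, NaH2PO4, 2-methyl-2-butene, tBuOH/H2O, rt
Reagents that add atoms: sodium chlorite, [Na+].[O-]Cl=O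
Why: Pinnick oxidation takes the aryl aldehyde to the acid, and the alkene scavenges HOCl so that the electron-rich ring A is not chlorinated.

**Step 3**
Reactants: 4 4-(benzyloxy)benzyl chloride; 5 (R)-tert-butyldimethyl[2-(oxiran-2-yl)ethoxy]silane
Product: 7 (S)-1-[4-(benzyloxy)phenyl]-5-[(tert-butyldimethylsilyl)oxy]pentan-3-ol, via Grignard reagent 6 (not isolated)
Conditions: Mg, THF, 0 °C → rt; then CuI (10 mol %), 5, THF, −30 → 0 °C; aq. NH4Cl
Reagents that add atoms: none
Why: Copper-catalysed SN2 opening of the terminal epoxide at its CH2 carbon by the benzylic Grignard reagent forms C7–C8 and leaves the epoxide stereocentre untouched, so (R)-5 should give the (S)-alcohol (the descriptor changes only because the priority order changes).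

**Step 4**
Reactants: 3 3,4-bis(benzyloxy)-5-methoxybenzoic acid; 7 (S)-1-[4-(benzyloxy)phenyl]-5-[(tert-butyldimethylsilyl)oxy]pentan-3-ol
Product: 8 (S)-1-[4-(benzyloxy)phenyl]-5-[(tert-butyldimethylsilyl)oxy]pentan-3-yl 3,4-bis(benzyloxy)-5-methoxybenzoate
Conditions: DCC, DMAP (cat.), CH2Cl2, 0 °C → rt
Reagents that add atoms: none
Why: Steglich esterification acylates the secondary alcohol with retention, since no bond to the stereocentre is broken.

**Step 5**
Reactants: 8 (S)-1-[4-(benzyloxy)phenyl]-5-[(tert-butyldimethylsilyl)oxy]pentan-3-yl 3,4-bis(benzyloxy)-5-methoxybenzoate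
Product: 9 (S)-{[5-[4-(benzyloxy)phenyl]-3-({1-[3,4-bis(benzyloxy)-5-methoxyphenyl]ethenyl}oxy)pentyl]oxy}(tert-butyl)dimethylsilane
Conditions: Cp2TiMe2, toluene, 70 °C, dark; filtration through basic alumina
Reagents that add atoms: dimethyltitanocene, C[Ti](C)(C1C=CC=C1)C1C=CC=C1
Why: Petasis methylenation; Cp2Ti=CH2, formed by loss of methane, undergoes [2+2] cycloaddition and cycloreversion with the ester carbonyl to give the α-aryl vinyl ether under non-acidic conditions that silyl and benzyl ethers survive.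

**Step 6**
Reactants: 9 (S)-{[5-[4-(benzyloxy)phenyl]-3-({1-[3,4-bis(benzyloxy)-5-methoxyphenyl]ethenyl}oxy)pentyl]oxy}(tert-butyl)dimethylsilane
Product: 10 (S)-5-[4-(benzyloxy)phenyl]-3-({1-[3,4-bis(benzyloxy)-5-methoxyphenyl]ethenyl}oxy)pentan-1-ol
Conditions: Bu4NF, THF, 0 °C → rt; chromatography on Et3N-deactivated silica
Reagents that add atoms: none
Why: Fluoride cleaves the Si–O bond of the primary silyl ether under basic conditions that leave the acid-labile enol ether and the benzyl ethers intact.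

**Step 7**
Reactants: 10 (S)-5-[4-(benzyloxy)phenyl]-3-({1-[3,4-bis(benzyloxy)-5-methoxyphenyl]ethenyl}oxy)pentan-1-ol
Product: 11 (S)-5-[4-(benzyloxy)phenyl]-3-({1-[3,4-bis(benzyloxy)-5-methoxyphenyl]ethenyl}oxy)pentanal
Conditions: nPr4N[RuO4] (5 mol %), N-methylmorpholine N-oxide, 4 Å MS, CH2Cl2, 0 °C → rt; filtered through basic alumina and used at once
Reagents that add atoms: none
Why: Ley–Griffith oxidation stops at the aldehyde and is neither acidic nor strongly basic, which should protect the enol ether and limit β-elimination of the β-alkoxy aldehyde.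

**Step 8**
Reactants: 11 (S)-5-[4-(benzyloxy)phenyl]-3-({1-[3,4-bis(benzyloxy)-5-methoxyphenyl]ethenyl}oxy)pentanal
Product: 14 (2S,4R,6S)-2-[3,4-bis(benzyloxy)-5-methoxyphenyl]-6-{2-[4-(benzyloxy)phenyl]ethyl}oxan-4-ol, via oxocarbenium triflate 12 (not isolated), via trimethylsilyl ether 13 (not isolated)
Conditions: Et3SiH, 2,6-di-tert-butyl-4-methylpyridine (0.3 equiv), CH2Cl2, −78 °C, then Me3SiOTf (1.2 equiv), −78 → −40 °C; then K2CO3, MeOH, 0 °C
Reagents that add atoms: none
Why: Proposed new method: Me3SiOTf silylates the aldehyde oxygen of 11, the nucleophilic methylene terminus C3 of the enol ether O1–C2(ring A)=C3H2 adds to C4, and the resulting 2-aryl oxocarbenium ion 12, stabilised by O1 and ring A, is reduced by Et3SiH; the closest known reaction types are the Lewis-acid-mediated addition of alkyl enol ethers to aldehydes and acetals (Mukaiyama-type aldol, first stage of the Mukaiyama aldol–Prins cascade) and the silane reduction of cyclic oxocarbenium ions in reductive etherification. The oxane ring closes in the 6-(enolendo)-exo-trig mode, with C2=C3 inside and C4=O outside the new ring. C4 is controlled by C6: in the chair transition state the side chain on C6 is equatorial and the bulky silylated carbonyl oxygen is expected to be equatorial too (antiperiplanar to C2–C3 and remote from O1), which gives the 4,6-cis ring, the 1,3-anti relation of C4–O and C6–O1 that monodentate Lewis acids usually give with β-alkoxy aldehydes. C2 is controlled by the ring: axial hydride delivery to the half-chair of 12, with both substituents pseudo-equatorial, places ring A equatorial (2,6-cis). The step needs C–C bond formation to outrun protonation of the enol ether and direct reduction of the aldehyde; the intramolecular six-membered closure at −78 °C, the hindered pyridine base and the late addition of Me3SiOTf are meant to secure this. Methanolysis in the work-up removes the trimethylsilyl group from O4.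

**Step 9**
Reactants: 14 (2S,4R,6S)-2-[3,4-bis(benzyloxy)-5-methoxyphenyl]-6-{2-[4-(benzyloxy)phenyl]ethyl}oxan-4-ol
Product: 15 (2S,4R,6S)-2-(3,4-dihydroxy-5-methoxyphenyl)-6-[2-(4-hydroxyphenyl)ethyl]oxan-4-ol (CNP0186008.1)
Conditions: H2 (1 atm), Pd/C (10 wt %), EtOAc/MeOH, rt
Reagents that add atoms: none
Why: Hydrogenolysis of the three aryl benzyl ethers over Pd/C should be much faster than cleavage of the cyclic benzylic C2–O1 bond, and no stereocentre is touched.

**Compound list**
1 | 3,4-dihydroxy-5-methoxybenzaldehyde (5-hydroxyvanillin) | COc1cc(C=O)cc(O)c1O | starting material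
2 | 3,4-bis(benzyloxy)-5-methoxybenzaldehyde | COc1cc(C=O)cc(OCc2ccccc2)c1OCc1ccccc1 | intermediate
3 | 3,4-bis(benzyloxy)-5-methoxybenzoic acid | COc1cc(C(=O)O)cc(OCc2ccccc2)c1OCc1ccccc1 | intermediate
4 | 4-(benzyloxy)benzyl chloride | ClCc1ccc(OCc2ccccc2)cc1 | starting material
5 | (R)-tert-butyldimethyl[2-(oxiran-2-yl)ethoxy]silane | CC(C)(C)[Si](C)(C)OCC[C@@H]1CO1 | starting material
6 | [4-(benzyloxy)benzyl]magnesium chloride | Cl[Mg]Cc1ccc(OCc2ccccc2)cc1 | intermediate (not isolated)
7 | (S)-1-[4-(benzyloxy)phenyl]-5-[(tert-butyldimethylsilyl)oxy]pentan-3-ol | CC(C)(C)[Si](C)(C)OCC[C@H](CCc1ccc(OCc2ccccc2)cc1)O | intermediate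
8 | (S)-1-[4-(benzyloxy)phenyl]-5-[(tert-butyldimethylsilyl)oxy]pentan-3-yl 3,4-bis(benzyloxy)-5-methoxybenzoate | CC(C)(C)[Si](C)(C)OCC[C@H](CCc1ccc(OCc2ccccc2)cc1)OC(=O)c1cc(OC)c(OCc2ccccc2)c(OCc2ccccc2)c1 | intermediate
9 | (S)-{[5-[4-(benzyloxy)phenyl]-3-({1-[3,4-bis(benzyloxy)-5-methoxyphenyl]ethenyl}oxy)pentyl]oxy}(tert-butyl)dimethylsilane | CC(C)(C)[Si](C)(C)OCC[C@H](CCc1ccc(OCc2ccccc2)cc1)OC(=C)c1cc(OC)c(OCc2ccccc2)c(OCc2ccccc2)c1 | intermediate
10 | (S)-5-[4-(benzyloxy)phenyl]-3-({1-[3,4-bis(benzyloxy)-5-methoxyphenyl]ethenyl}oxy)pentan-1-ol | OCC[C@H](CCc1ccc(OCc2ccccc2)cc1)OC(=C)c1cc(OC)c(OCc2ccccc2)c(OCc2ccccc2)c1 | intermediate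
11 | (S)-5-[4-(benzyloxy)phenyl]-3-({1-[3,4-bis(benzyloxy)-5-methoxyphenyl]ethenyl}oxy)pentanal | O=CC[C@H](CCc1ccc(OCc2ccccc2)cc1)OC(=C)c1cc(OC)c(OCc2ccccc2)c(OCc2ccccc2)c1 | intermediate
12 | (4R,6S)-2-[3,4-bis(benzyloxy)-5-methoxyphenyl]-6-{2-[4-(benzyloxy)phenyl]ethyl}-4-[(trimethylsilyl)oxy]-3,4,5,6-tetrahydropyrylium triflate (O1=C2 cation) | COc1cc(C2=[O+][C@@H](CCc3ccc(OCc4ccccc4)cc3)C[C@@H](O[Si](C)(C)C)C2)cc(OCc3ccccc3)c1OCc1ccccc1.[O-]S(=O)(=O)C(F)(F)F | intermediate (not isolated)
13 | (2S,4R,6S)-2-[3,4-bis(benzyloxy)-5-methoxyphenyl]-6-{2-[4-(benzyloxy)phenyl]ethyl}-4-[(trimethylsilyl)oxy]oxane | COc1cc([C@@H]2C[C@H](O[Si](C)(C)C)C[C@H](CCc3ccc(OCc4ccccc4)cc3)O2)cc(OCc3ccccc3)c1OCc1ccccc1 | intermediate (not isolated)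
14 | (2S,4R,6S)-2-[3,4-bis(benzyloxy)-5-methoxyphenyl]-6-{2-[4-(benzyloxy)phenyl]ethyl}oxan-4-ol | COc1cc([C@@H]2C[C@H](O)C[C@H](CCc3ccc(OCc4ccccc4)cc3)O2)cc(OCc3ccccc3)c1OCc1ccccc1 | intermediate
15 | (2S,4R,6S)-2-(3,4-dihydroxy-5-methoxyphenyl)-6-[2-(4-hydroxyphenyl)ethyl]oxan-4-ol | COc1cc([C@@H]2C[C@H](O)C[C@H](CCc3ccc(O)cc3)O2)cc(O)c1O | target

**Step count**
Total steps: 9. Longest linear sequence: 8 (steps 1, 2, 4, 5, 6, 7, 8, 9 from compound 1).

**Steps most likely to fail**

Step 8 (proposed new method). What may go wrong: poor facial selectivity at C4 if the silylated carbonyl oxygen does not hold the equatorial site in the closure; protonation of the enol ether followed by silane reduction to an open-chain benzylic ether; direct reduction of the aldehyde before C–C bond formation. Fallback, known chemistry: a Prins cyclisation, which builds the same ring through the C2–C3 and C4–O bonds. It sets out from Grignard reagent 6 and aldehyde 2. Reagent 6 opens (R)-2-allyloxirane (CuI cat., THF, −30 → 0 °C) to give (S)-1-[4-(benzyloxy)phenyl]hex-5-en-3-ol F1. F1 and 2 with CF3CO2H in CH2Cl2 should give, through the (E)-oxocarbenium ion in a chair and equatorial capture of the C4 cation, the all-cis (2S,4R,6S)-2-[3,4-bis(benzyloxy)-5-methoxyphenyl]-6-{2-[4-(benzyloxy)phenyl]ethyl}oxan-4-yl trifluoroacetate F2. K2CO3 in MeOH removes the ester, and the fallback comes back to the route at 14.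

Step 5. What may go wrong: incomplete methylenation of the hindered, electron-rich aryl ester, and hydrolysis of the α-aryl enol ether during isolation. Fallback: make the enol ether by C–O bond formation and elimination instead of carbonyl methylenation. It sets out from aldehyde 2 and alcohol 7. Wittig methylenation of 2 (Ph3P=CH2, THF) gives 1,2-bis(benzyloxy)-3-methoxy-5-vinylbenzene F3. Alkoxy-iodination of F3 with 7 and N-iodosuccinimide (CH2Cl2, −20 °C) places the alkoxy group at the benzylic carbon and gives the β-iodo ether {[(3S)-5-[4-(benzyloxy)phenyl]-3-{1-[3,4-bis(benzyloxy)-5-methoxyphenyl]-2-iodoethoxy}pentyl]oxy}(tert-butyl)dimethylsilane F4, as both epimers at the benzylic carbon. Dehydroiodination with KOtBu in THF removes that centre, and the fallback comes back to the route at 9.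

Step 7 (with the handling of 10 from step 6). What may go wrong: acid-triggered addition of the free primary hydroxyl to the enol ether (closure to a cyclic ketal), and β-elimination of the enolate-type leaving group from the β-(vinyloxy) aldehyde. Fallback: never have a free hydroxyl or aldehyde beside the enol ether, by adjusting the oxidation level at the ester stage and carrying C4 as a dibenzyl acetal. It sets out from ester 8. HF·pyridine (THF/pyridine, 0 °C) gives (S)-1-[4-(benzyloxy)phenyl]-5-hydroxypentan-3-yl 3,4-bis(benzyloxy)-5-methoxybenzoate F5. Dess–Martin periodinane with NaHCO3 gives (S)-1-[4-(benzyloxy)phenyl]-5-oxopentan-3-yl 3,4-bis(benzyloxy)-5-methoxybenzoate F6. Benzyloxytrimethylsilane with catalytic Me3SiOTf (CH2Cl2, −78 °C) gives (S)-5,5-bis(benzyloxy)-1-[4-(benzyloxy)phenyl]pentan-3-yl 3,4-bis(benzyloxy)-5-methoxybenzoate F7. Petasis methylenation as in step 5 gives the enol ether–acetal (S)-5-[4-(benzyloxy)-3-({5,5-bis(benzyloxy)-1-[4-(benzyloxy)phenyl]pentan-3-yl}oxy)ethenyl... more simply named 5-{1-[(3S)-5,5-bis(benzyloxy)-1-[4-(benzyloxy)phenyl]pentan-3-yl]oxyethenyl}-1,2-bis(benzyloxy)-3-methoxybenzene F8. Catalytic Me3SiOTf with Et3SiH, as in step 8, ionises the acetal; the same closure and reduction should give (2S,4R,6S)-4-(benzyloxy)-2-[3,4-bis(benzyloxy)-5-methoxyphenyl]-6-{2-[4-(benzyloxy)phenyl]ethyl}oxane F9. This ring closure is the acetal variant of the unproven step 8 and carries the same uncertainty. The hydrogenolysis of step 9 then removes four benzyl groups, and the fallback comes back to the route at 15.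

**Further compounds**
F1 | step 8 | (S)-1-[4-(benzyloxy)phenyl]hex-5-en-3-ol | C=CC[C@H](CCc1ccc(OCc2ccccc2)cc1)O
F2 | step 8 | (2S,4R,6S)-2-[3,4-bis(benzyloxy)-5-methoxyphenyl]-6-{2-[4-(benzyloxy)phenyl]ethyl}oxan-4-yl trifluoroacetate | COc1cc([C@@H]2C[C@H](OC(=O)C(F)(F)F)C[C@H](CCc3ccc(OCc4ccccc4)cc3)O2)cc(OCc3ccccc3)c1OCc1ccccc1
F3 | step 5 | 1,2-bis(benzyloxy)-3-methoxy-5-vinylbenzene | C=Cc1cc(OC)c(OCc2ccccc2)c(OCc2ccccc2)c1
F4 | step 5 | {[(3S)-5-[4-(benzyloxy)phenyl]-3-{1-[3,4-bis(benzyloxy)-5-methoxyphenyl]-2-iodoethoxy}pentyl]oxy}(tert-butyl)dimethylsilane (both epimers at the benzylic carbon) | CC(C)(C)[Si](C)(C)OCC[C@H](CCc1ccc(OCc2ccccc2)cc1)OC(CI)c1cc(OC)c(OCc2ccccc2)c(OCc2ccccc2)c1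
F5 | step 7 | (S)-1-[4-(benzyloxy)phenyl]-5-hydroxypentan-3-yl 3,4-bis(benzyloxy)-5-methoxybenzoate | OCC[C@H](CCc1ccc(OCc2ccccc2)cc1)OC(=O)c1cc(OC)c(OCc2ccccc2)c(OCc2ccccc2)c1
F6 | step 7 | (S)-1-[4-(benzyloxy)phenyl]-5-oxopentan-3-yl 3,4-bis(benzyloxy)-5-methoxybenzoate | O=CC[C@H](CCc1ccc(OCc2ccccc2)cc1)OC(=O)c1cc(OC)c(OCc2ccccc2)c(OCc2ccccc2)c1
F7 | step 7 | (S)-5,5-bis(benzyloxy)-1-[4-(benzyloxy)phenyl]pentan-3-yl 3,4-bis(benzyloxy)-5-methoxybenzoate | C(C[C@H](CCc1ccc(OCc2ccccc2)cc1)OC(=O)c1cc(OC)c(OCc2ccccc2)c(OCc2ccccc2)c1)(OCc1ccccc1)OCc1ccccc1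
F8 | step 7 | 5-{1-[(3S)-5,5-bis(benzyloxy)-1-[4-(benzyloxy)phenyl]pentan-3-yl]oxyethenyl}-1,2-bis(benzyloxy)-3-methoxybenzene | C(C[C@H](CCc1ccc(OCc2ccccc2)cc1)OC(=C)c1cc(OC)c(OCc2ccccc2)c(OCc2ccccc2)c1)(OCc1ccccc1)OCc1ccccc1
F9 | step 7 | (2S,4R,6S)-4-(benzyloxy)-2-[3,4-bis(benzyloxy)-5-methoxyphenyl]-6-{2-[4-(benzyloxy)phenyl]ethyl}oxane | COc1cc([C@@H]2C[C@H](OCc3ccccc3)C[C@H](CCc3ccc(OCc4ccccc4)cc3)O2)cc(OCc3ccccc3)c1OCc1ccccc1
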